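Remark on the chemistry: atom labels follow the isochromanone numbering (C1 lactone carbonyl, O2, C3, C4, C4a, C5 to C8, C8a); the side chain is C1' (ArCH2), C2' (CHOAc) and C3' (CMe2OH). LiN(i-Pr)2 and LiN(SiMe3)2 are taken as commercial solutions.

## Structural features

The target is a 3,4-dihydroisocoumarin: a benzene ring fused through C4a–C8a to a six-membered lactone (C1, O2, C3, C4) whose C3 carries a methyl group and is an (S) stereocentre. The benzene ring bears a hydroxyl on C8 (peri to the lactone carbonyl and hydrogen-bonded to it), a three-carbon branch on C7, a methoxy group on C6 and its only hydrogen on C5. The branch is C1'H2–C2'H(OAc)–C3'(CH3)2OH, with the second (S) stereocentre at C2'. C2' lies seven bonds from C3, so the two stereocentres are not neighbours, cannot control each other, and each has to be set or brought in independently. Fragile groups are the secondary acetate beside a free tertiary alcohol (acyl shift, hydrolysis), the tertiary carbinol that acid can dehydrate or close onto the C8 oxygen as a dimethylchroman, the base-sensitive lactone and the electron-rich phenol. The real difficulty is twofold: the contiguous C8 OH / C7 alkyl / C6 OMe pattern on a ring substituted at five of six positions, and the placing of one acyl group on exactly one of three hydroxyls. The key step exploits that this array, with C5–H and the lactone-bearing C4a–C8a edge, is what results when a vinylketene (supplying C8, C5, C4a, C8a) combines with a 1-methoxyalkyne (supplying C7 and C6).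

## Logic of the disconnections

**24 to 23.** The last bond cut is the O–CH2Ph bond on the C3' oxygen. With the acetate already on C2', no acylation has to tell phenol, secondary and tertiary hydroxyl apart at the end, and no acid meets the carbinol. The endgame shrinks to one neutral step. The forward step must remove benzyl without touching lactone, aryl ether or acetate.

**23 to 8 and 18.** Four bonds are cut: C4a–C5, C5–C6, C7–C8 and C8–C8a. This removes the whole benzene ring and leaves two fragments that each hold one stereocentre and no arene. The forward step must generate a vinylketene from 8, join its carbonyl carbon to the alkyne carbon of 18 that bears C1', and close the ring onto pyranone C3. 18 must therefore contain no free hydroxyl that could trap a ketene.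

**18 to 17.** The acetyl C–O bond at C2' is cut. Acylation is placed here because this is the only hydroxyl in the molecule at that stage. The side-chain oxygens are carried as acetate and benzyl ether rather than as a cyclic ketal, because a ketal would have to be formed with acid on an acid-labile alkynyl ether and later removed with acid beside the phenol. The forward acylation must stay basic.

**17 to 14 and 15.** The C1'–C(sp) bond is cut, giving an epoxide electrophile and the two-carbon acetylide 16 derived from 15. The gain is a C2 plus C5 assembly with the stereocentre untouched. The demand is attack only at the unsubstituted epoxide carbon.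

**14 back to 9.** In turn the epoxide C–O bond (14 to 12), the ketal (12 to 11), the benzyl ether (11 to 10) and the two C–CH3 bonds at C3' (10 to 9) are cut. This reaches a chiral-pool ester whose stereocentre becomes C2' without ever breaking one of its bonds. The demands are selective activation of the primary hydroxyl and a protecting group on the tertiary oxygen that cannot migrate.

**8 to 6.** The C=N2 bond is cut (diazo transfer to a methyl ketone) rather than the acyl–CHN2 bond. Acylating a diazoalkane would expose a nucleophilic 1,3-dipole to the doubly activated C3=C4 bond of the pyranone. The demand is clean kinetic enolisation of the methyl group.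

**6 to 4.** The bond from pyranone C4 to the acetyl carbon is cut, leading to an enol triflate and an acyl-anion equivalent. The demand is a cross-coupling under neutral conditions.

**4 back to 1.** The O–S bond (4 to 3), the lactone O–C bond (3 to 2) and the C2–C3 bond of 2 (Claisen condensation, 2 to 1) are cut. This arrives at a chiral-pool hydroxy ester whose carbinol carbon becomes C3. The demand is that the free hydroxyl survives the condensation as its alkoxide.

## Other disconnections considered

**Alternative 1:** The cut opens the lactone at C3–C4 and O2–C1, leading to the fully substituted homophthalic anhydride A1 and acetaldehyde A2. In the forward step a cinchona-derived hydrogen-bonding squaramide would enolise A1 at C4, add it to A2 and let the new alkoxide acylate on the aryl-bound carbonyl, giving the trans acid A3.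
- In favour: it closes the heterocycle and sets C3 catalytically in one metal-free operation at ambient temperature, and the reaction class is established for homophthalic anhydrides.
- Against: the C4 carboxyl of A3 is absent from the target and, being an unactivated benzylic acid, needs a radical decarboxylation.
- Against: A2 is small, volatile and enolisable, so facial discrimination and self-condensation are concerns.
- Against: A1 already contains the hard part, because its OBn/prenyl/OMe array must be built by stepwise aromatic substitution.
- Against: the benzyl ether of A3 cannot be hydrogenolysed beside the prenyl alkene, and the side chain still needs asymmetric dihydroxylation and monoacetylation next to a phenol.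
- Comparison: structurally this plan solves the easy ring and leaves the arene, whereas the chosen plan solves the arene. Mechanistically it is ionic and mild, with no diazo compound and no photoreactor, and on that point it is the better of the two. In step economy it is the longer, and C2' would rest on late reagent control instead of the chiral pool.

**Alternative 2:** The cut is at C8–C8a and C5–C4a, giving the 2-prenyl 1,3-dioxygenated diene A4 and the chiral alkynoate A5. Forward, a thermal [4+2] cycloaddition is followed by loss of the alkoxy group at C8 to aromatise, then desilylation and lactonisation to the prenyl isochromanone A6.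
- In favour: the polarity match of such dienes with alkynoates gives the required regiochemistry, C3 comes from the chiral pool, both rings form in one flask, and A4 and A5 are each a few steps from simple materials.
- Against: a β-alkyl alkynoate is a sluggish dienophile and the diene carries a 2-substituent, so forcing temperatures and diene decomposition are likely.
- Against: after A6 the side chain needs asymmetric dihydroxylation on a free ortho-prenyl phenol and an acetylation that must distinguish secondary hydroxyl, tertiary hydroxyl and phenol.
- Comparison: on regiochemical logic the two plans are equal. On the number of steps to the arene and on avoiding light and diazo chemistry this alternative is the better. The chosen plan is the better in carrying the finished, oxygenated side chain through the ring-forming step, so that one neutral deprotection remains and both stereocentres come from the chiral pool.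

**Alternative 3:** The cut is at C7–C1' and C8a–C4a, leading to the open-chain diketo dioxinone prenyl ester A7. Forward, a zerovalent palladium–phosphine catalyst ionises the ester, decarboxylation and C-prenylation between the two carbonyls follow, and a carbonate base drives aldol closure and dehydration to the benzodioxinone A8.
- In favour: it is biomimetic, places the prenyl group between the two oxygens, and distinguishes the two phenolic oxygens (one free for methylation, one held in the ketal); C3 again comes from the chiral pool.
- Against: A7 is a sensitive polycarbonyl compound reached by a linear series of acylations, and prenyl transfer can also give branched or O-allylated material.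
- Against: after A8 at least O-methylation, desilylation with translactonisation, asymmetric dihydroxylation and selective acetylation remain.
- Comparison: on differentiation of the two ring oxygens the plans are equal, since the chosen plan takes the methoxy from the alkynyl ether. On mildness of the ring-forming step this alternative is the better. On step count and on security of the C2' configuration the chosen plan is the better.

Key step: step 12

## Route

Step 1
Reactants: 1 ethyl (S)-3-hydroxybutanoate
Product: 2 tert-butyl (S)-5-hydroxy-3-oxohexanoate
Conditions: t-BuOAc (3.5 equiv), LiN(i-Pr)2 (3.5 equiv), THF, −78 °C; then 1, −78 → −20 °C; AcOH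
Reagents that add atoms: tert-butyl acetate, CC(=O)OC(C)(C)C
Why: Crossed Claisen condensation: the excess lithium enolate first deprotonates the hydroxyl of 1 and then acylates at the ester carbonyl, and the product rests as its dianion until the quench. The carbinol carbon (the later C3) is not involved.

Step 2
Reactants: 2 tert-butyl (S)-5-hydroxy-3-oxohexanoate
Product: 3 (S)-6-methyldihydro-2H-pyran-2,4(3H)-dione
Conditions: CF3CO2H, CH2Cl2, 0 °C → rt
Reagents that add atoms: none
Why: Acid-mediated loss of the tert-butyl group and lactonisation of the δ-hydroxy β-keto ester is the standard entry to 6-substituted 4-hydroxy-5,6-dihydropyran-2-ones. The stereocentre keeps its C–O bond.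

Step 3
Reactants: 3 (S)-6-methyldihydro-2H-pyran-2,4(3H)-dione
Product: 4 (S)-6-methyl-2-oxo-5,6-dihydro-2H-pyran-4-yl trifluoromethanesulfonate
Conditions: Tf2O, Et3N, CH2Cl2, −78 °C
Reagents that add atoms: trifluoromethanesulfonic anhydride, O=S(=O)(OS(=O)(=O)C(F)(F)F)C(F)(F)F
Why: O-Sulfonylation of the enol form of the cyclic β-keto lactone gives the enol triflate. Low temperature and an amine base avoid ring-opening elimination.

Step 4
Reactants: 4 (S)-6-methyl-2-oxo-5,6-dihydro-2H-pyran-4-yl trifluoromethanesulfonate
Product: 6 (S)-4-acetyl-6-methyl-5,6-dihydro-2H-pyran-2-one, via ethoxyvinyl pyranone 5 (not isolated)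
Conditions: Bu3Sn(C(OEt)=CH2), Pd(PPh3)4 (5 mol%), LiCl, 1,4-dioxane, 80 °C; then 1 M HCl, THF, rt
Reagents that add atoms: tributyl(1-ethoxyvinyl)stannane, CCCC[Sn](CCCC)(CCCC)C(=C)OCC; water, O
Why: Stille coupling of an electron-poor enol triflate with an α-alkoxyvinylstannane, then hydrolysis of the enol ether, unmasks the methyl ketone. The conditions are neutral to weakly acidic, which the lactone tolerates.

Step 5
Reactants: 6 (S)-4-acetyl-6-methyl-5,6-dihydro-2H-pyran-2-one
Product: 8 (S)-4-(2-diazoacetyl)-6-methyl-5,6-dihydro-2H-pyran-2-one, via trifluoroacetyl diketone 7 (not isolated)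
Conditions: LiN(SiMe3)2, THF, −78 °C; CF3CO2CH2CF3, −78 °C; aq. HCl work-up; then 4-AcNHC6H4SO2N3, Et3N, H2O (1 equiv), MeCN, rt
Reagents that add atoms: 4-acetamidobenzenesulfonyl azide, CC(=O)Nc1ccc(cc1)S(=O)(=O)N=[N+]=[N-]; 2,2,2-trifluoroethyl trifluoroacetate, FC(F)(F)COC(=O)C(F)(F)F (its trifluoroacetyl group is held only by 7)
Why: Detrifluoroacetylative diazo transfer: the kinetic enolate of the methyl ketone is trifluoroacetylated, the activated diketone 7 takes the diazo group from the sulfonyl azide under mild amine base, and the trifluoroacetyl group leaves on the sulfonamide. This is the established way to α'-diazo enones and keeps nucleophilic diazoalkanes away from the doubly activated C3=C4 bond.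

Step 6
Reactants: 9 methyl (S)-2,2-dimethyl-1,3-dioxolane-4-carboxylate
Product: 10 (S)-2-(2,2-dimethyl-1,3-dioxolan-4-yl)propan-2-ol
Conditions: MeMgBr (2.5 equiv), THF, 0 °C → rt; sat. aq. NH4Cl
Reagents that add atoms: methylmagnesium bromide, C[Mg]Br
Why: Double Grignard addition to the ester gives the tertiary carbinol. Addition outruns enolisation at the α-carbon, so the glycerate stereocentre (the later C2') is retained.

Step 7
Reactants: 10 (S)-2-(2,2-dimethyl-1,3-dioxolan-4-yl)propan-2-ol
Product: 11 (S)-4-[2-(benzyloxy)propan-2-yl]-2,2-dimethyl-1,3-dioxolane
Conditions: NaH, BnBr, Bu4NI (cat.), DMF, 0 → 50 °C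
Reagents that add atoms: benzyl bromide, BrCc1ccccc1
Why: Williamson etherification of the tertiary alkoxide with a reactive benzylic halide under iodide catalysis; the ketal is inert to base. Benzyl is chosen because it cannot migrate to a neighbouring alkoxide and leaves by neutral hydrogenolysis.

Step 8
Reactants: 11 (S)-4-[2-(benzyloxy)propan-2-yl]-2,2-dimethyl-1,3-dioxolane
Product: 12 (S)-3-(benzyloxy)-3-methylbutane-1,2-diol
Conditions: AcOH/H2O (4:1), 40 °C
Reagents that add atoms: none
Why: Mild aqueous acid hydrolyses the terminal isopropylidene ketal. The tertiary benzyl ether survives because its ionisation is disfavoured by the neighbouring oxygenated carbon.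

Step 9
Reactants: 12 (S)-3-(benzyloxy)-3-methylbutane-1,2-diol
Product: 14 (S)-2-[2-(benzyloxy)propan-2-yl]oxirane, via primary tosylate 13 (not isolated)
Conditions: TsCl, Et3N, Bu2SnO (2 mol%), CH2Cl2, 0 °C → rt; then K2CO3, MeOH, 0 °C → rt
Reagents that add atoms: 4-toluenesulfonyl chloride, Cc1ccc(cc1)S(Cl)(=O)=O (its sulfonyl group is held only by 13)
Why: Tin-catalysed sulfonylation is selective for the primary hydroxyl of a terminal 1,2-diol, and base then closes the epoxide by intramolecular SN2 displacement at the primary carbon. The C–O bond of the stereocentre is never broken, so its configuration is retained.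

Step 10
Reactants: 14 (S)-2-[2-(benzyloxy)propan-2-yl]oxirane; 15 chloroacetaldehyde dimethyl acetal
Product: 17 (S)-2-(benzyloxy)-6-methoxy-2-methylhex-5-yn-3-ol, via lithium methoxyacetylide 16 (not isolated)
Conditions: 15, LiNEt2 (from Et2NH, n-BuLi; 3.0 equiv per 15), THF, −10 °C → rt; then 14, DMPU, rt → 40 °C; H2O; chromatography on Et3N-deactivated silica
Reagents that add atoms: lithium diethylamide, [Li]N(CC)CC (its lithium is held only by 16)
Why: Twofold elimination (methanol, then HCl) from 15 and deprotonation is the known in-flask route to alkoxyacetylides, and 16 then opens the epoxide by SN2 attack at its unsubstituted carbon, helped by the dipolar co-solvent. The stereocentre is untouched and the benzyl ether cannot shift to the new alkoxide.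

Step 11
Reactants: 17 (S)-2-(benzyloxy)-6-methoxy-2-methylhex-5-yn-3-ol
Product: 18 (S)-2-(benzyloxy)-6-methoxy-2-methylhex-5-yn-3-yl acetate
Conditions: Ac2O, Et3N, DMAP (10 mol%), CH2Cl2, 0 °C → rt
Reagents that add atoms: acetic anhydride, CC(=O)OC(C)=O
Why: DMAP-catalysed acylation of the only free hydroxyl. The medium stays basic throughout, as the acid-labile alkynyl ether requires.

Step 12
Reactants: 8 (S)-4-(2-diazoacetyl)-6-methyl-5,6-dihydro-2H-pyran-2-one; 18 (S)-2-(benzyloxy)-6-methoxy-2-methylhex-5-yn-3-yl acetate
Product: 23 (S)-3-(benzyloxy)-1-[(S)-8-hydroxy-6-methoxy-3-methyl-1-oxoisochroman-7-yl]-3-methylbutan-2-yl acetate, via vinylketene 19 (not isolated), via vinylcyclobutenone 20 (not isolated), via dienylketene 21 (not isolated), via cyclohexadienone 22 (not isolated)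
Conditions: 8, 18 (1.2 equiv), ClCH2CH2Cl (0.05 M), hν (medium-pressure Hg lamp, Pyrex), rt; then 80 °C in the dark
Reagents that add atoms: none
Why: Light expels N2 from 8 and pyranone C4 migrates to the carbene carbon (Wolff rearrangement, new C4a–C5 bond), giving vinylketene 19 conjugated with the C3=C4 bond of the lactone ring. The electrophilic ketene carbon is attacked by the electron-rich carbon of 18 that bears C1', and the [2+2] cycloaddition (C7–C8 and C5–C6) gives the 3-methoxy-4-vinylcyclobutenone 20. At 80 °C 20 opens by 4π electrocyclic cleavage to dienylketene 21, which closes the benzene ring by a thermal disrotatory 6π electrocyclisation between the ketene carbon and pyranone C3 (C8–C8a); enolisation of cyclohexadienone 22 gives the C8 phenol. The closest known reaction type is the second-generation Danheiser benzannulation (photochemical Wolff rearrangement of an α-diazo enone in the presence of a 1-alkoxyalkyne), applied here to an enone that is part of an unsaturated lactone. No stereocentre is formed: C3 and C2' enter unchanged, neither is α to a carbonyl group or part of a pericyclic array, and the sp3 centres of 20 and 22 disappear on aromatisation. The step needs one regiochemistry in the [2+2] event, and the polarisation of the alkynyl ether (oxygen lone pair making the C1'-bearing carbon nucleophilic) secures that this carbon bonds to the ketene carbonyl carbon, which puts the side chain at C7 between OH and OMe. The 6π closure needs a small inward substituent at the terminus, and the lactone ring holds its carbonyl outward and hydrogen inward at pyranone C3. The acetate and benzyl ether leave no hydroxyl in 18 that could trap either ketene.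

Step 13
Reactants: 23 (S)-3-(benzyloxy)-1-[(S)-8-hydroxy-6-methoxy-3-methyl-1-oxoisochroman-7-yl]-3-methylbutan-2-yl acetate
Product: 24 (S)-3-hydroxy-1-[(S)-8-hydroxy-6-methoxy-3-methyl-1-oxoisochroman-7-yl]-3-methylbutan-2-yl acetate
Conditions: H2 (1 atm), Pd(OH)2/C, EtOAc, rt
Reagents that add atoms: none
Why: Hydrogenolysis of the benzyl C–O bond under neutral conditions frees the tertiary alcohol. Aryl ether, phenol, lactone and acetate are inert, and without acid or base the acetate should stay on C2'.

## Compound list

1 | ethyl (S)-3-hydroxybutanoate | CCOC(=O)C[C@H](C)O | starting material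
2 | tert-butyl (S)-5-hydroxy-3-oxohexanoate | C[C@H](O)CC(=O)CC(=O)OC(C)(C)C | intermediate
3 | (S)-6-methyldihydro-2H-pyran-2,4(3H)-dione (enol form: (S)-4-hydroxy-6-methyl-5,6-dihydro-2H-pyran-2-one) | C[C@H]1CC(=O)CC(=O)O1 | intermediate
4 | (S)-6-methyl-2-oxo-5,6-dihydro-2H-pyran-4-yl trifluoromethanesulfonate | C[C@H]1CC(OS(=O)(=O)C(F)(F)F)=CC(=O)O1 | intermediate
5 | (S)-4-(1-ethoxyvinyl)-6-methyl-5,6-dihydro-2H-pyran-2-one | C[C@H]1CC(C(=C)OCC)=CC(=O)O1 | intermediate
6 | (S)-4-acetyl-6-methyl-5,6-dihydro-2H-pyran-2-one | C[C@H]1CC(C(C)=O)=CC(=O)O1 | intermediate
7 | (S)-6-methyl-4-(4,4,4-trifluoro-3-oxobutanoyl)-5,6-dihydro-2H-pyran-2-one | C[C@H]1CC(C(=O)CC(=O)C(F)(F)F)=CC(=O)O1 | intermediate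
8 | (S)-4-(2-diazoacetyl)-6-methyl-5,6-dihydro-2H-pyran-2-one | C[C@H]1CC(C(=O)C=[N+]=[N-])=CC(=O)O1 | intermediate
9 | methyl (S)-2,2-dimethyl-1,3-dioxolane-4-carboxylate | COC(=O)[C@@H]1COC(C)(C)O1 | starting material
10 | (S)-2-(2,2-dimethyl-1,3-dioxolan-4-yl)propan-2-ol | CC(C)(O)[C@@H]1COC(C)(C)O1 | intermediate
11 | (S)-4-[2-(benzyloxy)propan-2-yl]-2,2-dimethyl-1,3-dioxolane | CC(C)(OCc1ccccc1)[C@@H]1COC(C)(C)O1 | intermediate
12 | (S)-3-(benzyloxy)-3-methylbutane-1,2-diol | CC(C)(OCc1ccccc1)[C@@H](O)CO | intermediate
13 | (S)-3-(benzyloxy)-2-hydroxy-3-methylbutyl 4-methylbenzenesulfonate | CC(C)(OCc1ccccc1)[C@@H](O)COS(=O)(=O)c1ccc(C)cc1 | intermediate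
14 | (S)-2-[2-(benzyloxy)propan-2-yl]oxirane | CC(C)(OCc1ccccc1)[C@@H]1CO1 | intermediate
15 | chloroacetaldehyde dimethyl acetal (2-chloro-1,1-dimethoxyethane) | COC(CCl)OC | starting material
16 | lithium methoxyacetylide | [Li]C#COC | intermediate
17 | (S)-2-(benzyloxy)-6-methoxy-2-methylhex-5-yn-3-ol | COC#CC[C@H](O)C(C)(C)OCc1ccccc1 | intermediate
18 | (S)-2-(benzyloxy)-6-methoxy-2-methylhex-5-yn-3-yl acetate | COC#CC[C@H](OC(C)=O)C(C)(C)OCc1ccccc1 | intermediate
19 | (S)-6-methyl-4-(2-oxoethenyl)-5,6-dihydro-2H-pyran-2-one | C[C@H]1CC(C=C=O)=CC(=O)O1 | intermediate
20 | (S)-3-(benzyloxy)-1-{2-methoxy-3-[(S)-6-methyl-2-oxo-5,6-dihydro-2H-pyran-4-yl]-4-oxocyclobut-1-en-1-yl}-3-methylbutan-2-yl acetate (cyclobutene sp3 carbon unassigned) | COC1=C(C[C@H](OC(C)=O)C(C)(C)OCc2ccccc2)C(=O)C1C3=CC(=O)O[C@@H](C)C3 | intermediate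
21 | 2-[(S)-2-acetoxy-3-(benzyloxy)-3-methylbutyl]-3-methoxy-4-[(S)-6-methyl-2-oxo-5,6-dihydro-2H-pyran-4-yl]buta-1,3-dien-1-one | O=C=C(C[C@H](OC(C)=O)C(C)(C)OCc1ccccc1)C(OC)=CC2=CC(=O)O[C@@H](C)C2 | intermediate
22 | (S)-3-(benzyloxy)-1-[(3S)-6-methoxy-3-methyl-1,8-dioxo-3,4,8,8a-tetrahydro-1H-isochromen-7-yl]-3-methylbutan-2-yl acetate (C8a unassigned) | COC1=C(C[C@H](OC(C)=O)C(C)(C)OCc3ccccc3)C(=O)C2C(=O)O[C@@H](C)CC2=C1 | intermediate
23 | (S)-3-(benzyloxy)-1-[(S)-8-hydroxy-6-methoxy-3-methyl-1-oxoisochroman-7-yl]-3-methylbutan-2-yl acetate | COc1cc2c(c(O)c1C[C@H](OC(C)=O)C(C)(C)OCc3ccccc3)C(=O)O[C@@H](C)C2 | intermediate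
24 | (S)-3-hydroxy-1-[(S)-8-hydroxy-6-methoxy-3-methyl-1-oxoisochroman-7-yl]-3-methylbutan-2-yl acetate | COc1cc2c(c(O)c1C[C@H](OC(C)=O)C(C)(C)O)C(=O)O[C@@H](C)C2 | target

## Step count and least certain steps

Total step count: 13. Longest linear sequence: 8 steps (9 to 24 through steps 6 to 13); the other branch runs 1 to 8 in 5 steps and joins at step 12.

**Step 12 (key step).** The most likely failures are photochemical channels that bypass the ketene (excitation of the ene-dione chromophore, carbene reactions without rearrangement), dimerisation or hydration of the electron-poor vinylketene before it meets the alkyne, cycloaddition of the diazo group of one molecule of 8 to the activated C3=C4 bond of another, and acylation of the product phenol by ketene. The cause is that an acceptor-substituted vinylketene held in a lactone ring has no direct precedent in this benzannulation. The fallback makes the same vinylketene 19 without light and without a diazo group. It sets out from 4: palladium-catalysed coupling with BrZnCH2CO2t-Bu (Pd(PPh3)4, THF) should give tert-butyl (S)-2-(6-methyl-2-oxo-5,6-dihydro-2H-pyran-4-yl)acetate F1. CF3CO2H then frees (S)-2-(6-methyl-2-oxo-5,6-dihydro-2H-pyran-4-yl)acetic acid F2, and oxalyl chloride converts it into (S)-2-(6-methyl-2-oxo-5,6-dihydro-2H-pyran-4-yl)acetyl chloride F3. Slow addition of F3 to 18 and Et3N in toluene (dehydrochlorination to 19 and [2+2] cycloaddition), filtration of the ammonium salt and heating should lead through 20, 21 and 22 back to the route at 23.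

**Step 5.** The likely failures are competing deprotonation at pyranone C5 (γ to the lactone carbonyl) followed by ring opening through β-elimination of the carboxylate, conjugate self-addition of the enolate to the ene-dione, and slow intermolecular cycloaddition of the product on concentration. The fallback sets out from 4. Hydroxycarbonylation (Pd(OAc)2, dppf, CO, KOAc, DMSO) should give (S)-6-methyl-2-oxo-5,6-dihydro-2H-pyran-4-carboxylic acid F4, and oxalyl chloride with catalytic DMF gives (S)-6-methyl-2-oxo-5,6-dihydro-2H-pyran-4-carbonyl chloride F5. Acylation of Me3SiCHN2 in MeCN/THF at 0 °C, cold and dilute to hold back dipolar addition to the alkene, returns to the route at 8.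

**Step 10.** The likely failures are slow SN2 opening of an epoxide flanked by a quaternary carbon without Lewis acid, competing opening by diethylamine or methoxide, and loss of the hydroxy alkynyl ether by acid-induced cyclisation during work-up. The fallback sets out from 15 and 14 and separates acetylide formation from the opening. NaNH2 in liquid NH3 converts 15 into sodium methoxyacetylide F6, which is protonated and distilled into cold THF as methoxyacetylene F7. n-BuLi at −78 °C then gives 16 in an amine-free medium, and BF3·OEt2 with 14 at −78 °C (Lewis-acid-activated opening) returns to the route at 17.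

**Step 11.** The likely failures are addition of acetic acid to, or hydration of, the alkynyl ether, cyclisation of 17 while it is handled as the free alcohol, and sluggish acylation of the hindered carbinol. The fallback avoids the free alcohol: setting out from 14 and 15, the lithium alkoxide formed in step 10 is not quenched but acetylated in the same flask with excess Ac2O at 0 °C (the excess also consumes diethylamine and methoxide), returning to the route at 18; no new compound arises on this way (F0).

## Further compounds

F1 | step 12 | tert-butyl (S)-2-(6-methyl-2-oxo-5,6-dihydro-2H-pyran-4-yl)acetate | C[C@H]1CC(CC(=O)OC(C)(C)C)=CC(=O)O1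
F2 | step 12 | (S)-2-(6-methyl-2-oxo-5,6-dihydro-2H-pyran-4-yl)acetic acid | C[C@H]1CC(CC(O)=O)=CC(=O)O1
F3 | step 12 | (S)-2-(6-methyl-2-oxo-5,6-dihydro-2H-pyran-4-yl)acetyl chloride | C[C@H]1CC(CC(Cl)=O)=CC(=O)O1
F4 | step 5 | (S)-6-methyl-2-oxo-5,6-dihydro-2H-pyran-4-carboxylic acid | C[C@H]1CC(C(O)=O)=CC(=O)O1
F5 | step 5 | (S)-6-methyl-2-oxo-5,6-dihydro-2H-pyran-4-carbonyl chloride | C[C@H]1CC(C(Cl)=O)=CC(=O)O1
F6 | step 10 | sodium methoxyacetylide | [Na]C#COC
F7 | step 10 | methoxyacetylene | COC#C
F0 | step 11 | none | none
A1 | alternative 1 | 8-(benzyloxy)-6-methoxy-7-(3-methylbut-2-en-1-yl)isochromane-1,3-dione | COc1cc2CC(=O)OC(=O)c2c(OCc3ccccc3)c1CC=C(C)C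
A2 | alternative 1 | acetaldehyde | CC=O
A3 | alternative 1 | (3S,4R)-8-(benzyloxy)-6-methoxy-3-methyl-7-(3-methylbut-2-en-1-yl)-1-oxoisochromane-4-carboxylic acid | COc1cc2c(c(OCc3ccccc3)c1CC=C(C)C)C(=O)O[C@@H](C)[C@@H]2C(=O)O
A4 | alternative 2 | {[1,3-dimethoxy-2-(3-methylbut-2-en-1-yl)buta-1,3-dien-1-yl]oxy}trimethylsilane | COC(=C)C(CC=C(C)C)=C(OC)O[Si](C)(C)C
A5 | alternative 2 | methyl (S)-5-[(tert-butyldimethylsilyl)oxy]hex-2-ynoate | COC(=O)C#CC[C@H](C)O[Si](C)(C)C(C)(C)C
A6 | alternative 2 | (S)-8-hydroxy-6-methoxy-3-methyl-7-(3-methylbut-2-en-1-yl)isochroman-1-one | COc1cc2c(c(O)c1CC=C(C)C)C(=O)O[C@@H](C)C2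
A7 | alternative 3 | 3-methylbut-2-en-1-yl (7S)-7-[(tert-butyldimethylsilyl)oxy]-2-(2,2-dimethyl-4-oxo-4H-1,3-dioxin-6-yl)-3,5-dioxooctanoate | CC1(C)OC(=O)C=C(O1)C(C(=O)OCC=C(C)C)C(=O)CC(=O)C[C@H](C)O[Si](C)(C)C(C)(C)C
A8 | alternative 3 | 5-[(S)-2-(tert-butyldimethylsilyloxy)propyl]-7-hydroxy-2,2-dimethyl-8-(3-methylbut-2-en-1-yl)-4H-benzo[d][1,3]dioxin-4-one | CC1(C)Oc2c(CC=C(C)C)c(O)cc(C[C@H](C)O[Si](C)(C)C(C)(C)C)c2C(=O)O1
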